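Slowness opened the meeting: the chair noted that the east and south-east flasks had reached just 13.5% and 13.6% mono adduct at 30.0 s, while the flasks in question are read at 2.5 min.

| flask | substrate | reagent | scavenger | remark | time |
|---|---|---|---|---|---|
| east | 0.045 M | 0.081 M | 0.054 M | run made earlier |  |
| south-east | 0.022 M | 0.081 M | 0.036 M | run made earlier |  |
| Friday's | 0.045 M | 0.0810 M | 0.0360 M |  | 2.5 min |
| Monday's | 0.045 M | 0.200 M | 0.0360 M |  | 2.5 min |

| run | time / s | mono adduct / % |
|---|---|---|
| east | 10.0 | 5.3 |
| east | 20.0 | 9.7 |
| east | 30.0 | 13.5 |
| south-east | 10.0 | 4.8 |
| south-east | 15.0 | 8.1 |
| south-east | 25.0 | 12.4 |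
| south-east | 30.0 | 13.6 |

(standard deviation of a reading: 0.5 percentage points)

- which of the two there is more of at the end, Friday's (mono adduct / bis adduct)
- which of the two there is more of at the end, Monday's (mono adduct / bis adduct)
- mono adduct at the end, in percent of the substrate charged, Friday's
- mono adduct at the end, in percent of the substrate charged, Monday's

I, taking the minutes, proposed to read the pace from the first readings. The mean yield at 10.0 s in the two runs, divided by that time and the reagent charge, gives a rate constant of 0.0623 M⁻¹ s⁻¹, a reading that carries the scatter of 0.5 percentage points. The logarithm of two over that constant and Friday's reagent charge gives 2.29 min. I called this the reagent half-life of substrate: the time in which substrate would halve with reagent held at its charge, a pseudo-first-order half-life. For Monday's flask it shortens to 0.926 min.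

I reckoned that 46.9% of the substrate would stand in Friday's flask at 2.5 min and 15.4% in Monday's. I warned that this holds reagent at its charge, although reagent is used, that it takes the first mono adduct readings as the substrate lost, and that it gives no split between mono and bis adduct.

The forecaster gave Friday's flask 31% mono adduct, the larger product being mono adduct, and Monday's 28%, the larger being bis adduct. The forecaster argued that “the curvature looks roughly first-order and independent of concentration” and took this as a sign of mono adduct being consumed onward.

    substrate + released group ⇌ idle adduct, settled at all times (K = 9.27 M⁻¹)
    scavenger + released group → scavenged by-product (k = 0.658 M⁻¹ s⁻¹)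
    substrate + reagent → mono adduct + released group (k = 0.0697 M⁻¹ s⁻¹)
    reagent + mono adduct → bis adduct + released group (k = 0.0513 M⁻¹ s⁻¹)

Friday's flask holds 36.6% mono adduct against the forecast's 31% at 2.5 min; the half-life at that moment, rescaled to the 67% of its reagent charge left, is 3.42 min, longer than the 2.5 min run, with 48% of the substrate standing and mono adduct then made 1.79 times faster than it is used up, each step taken net. Monday's half-life at the same moment, rescaled to the 73% of its reagent charge left, is 1.27 min, shorter than the run, with 17% of the substrate standing, bis adduct ahead at 41.9%, and mono adduct down from 39.3% at 1.25 min to 36.8%.

(The data were computed with constants of no real substance; the scatter is artificial.)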